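Everything rests on cutting C3–C4 of the lactone ring and on reading the C1'–C4' diene as the one-carbon-shifted isomer of a dienol ester. C3 is at once the carbon that bears O2 and the end of the diene. It is tied to benzylic C4 by the four atoms C4a, C8a, C1 and O2. An enantioselective Mizoroki-Heck cyclisation of a benzylic bromide therefore closes the lactone ring at C3–C4, sets C3 and moves the diene into its final place through an allylpalladium intermediate, in one operation. The precursor is achiral and open-chain: the dienol ester of plain (E)-octadec-2-enal with 2-acetoxy-6-(bromomethyl)benzoic acid.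

Key step: step 6

Numbering: isochroman-1-one numbering is used (C1 lactone carbonyl, O2, C3, C4, C4a, C5–C8, C8a, O8 on C8). The side chain is C1'–C17', counted from C3.

Assumption: the sense of induction of the chiral ligand in step 6 cannot be derived from a model with certainty. Both ligand enantiomers are commercial, and the one that leads to (R)-11 is used.

Step 1
Reactants: 1 heptadec-1-ene; 2 (E)-but-2-enal (crotonaldehyde)
Product: 3 (E)-octadec-2-enal
Conditions: second-generation Hoveyda-Grubbs catalyst (2 mol %), 2 (4 equiv), CH2Cl2, 40 °C
Reagents that add atoms: none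
Why: Olefin cross-metathesis of a terminal alkene with an electron-poor enal favours the cross product, should give the E-enal under thermodynamic control, and is driven by loss of a gaseous alkene.

Step 2
Reactants: 4 2-hydroxy-6-methylbenzoic acid
Product: 5 2-acetoxy-6-methylbenzoic acid
Conditions: Ac2O (1.5 equiv), H3PO4 (cat.), 60 °C; then H2O
Reagents that add atoms: acetic anhydride, CC(=O)OC(C)=O
Why: Acid-catalysed O-acetylation of a salicylic acid masks O8 and makes the arene poorer in electrons for step 4, and the aqueous quench hydrolyses any mixed anhydride.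

Step 3
Reactants: 5 2-acetoxy-6-methylbenzoic acid
Product: 6 2-acetoxy-6-methylbenzoyl chloride
Conditions: (COCl)2 (1.3 equiv), DMF (cat.), CH2Cl2, 0 °C to rt
Reagents that add atoms: oxalyl chloride, O=C(Cl)C(=O)Cl
Why: Acid chloride formation through the chloroiminium salt of DMF runs under mild conditions that leave the aryl acetate intact, and it removes the free acid that would lactonise onto a benzylic halide.

Step 4
Reactants: 6 2-acetoxy-6-methylbenzoyl chloride
Product: 7 2-acetoxy-6-(bromomethyl)benzoyl chloride
Conditions: NBS (1.05 equiv), AIBN (5 mol %), PhCF3, 85 °C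
Reagents that add atoms: N-bromosuccinimide, O=C1CCC(=O)N1Br
Why: Wohl-Ziegler bromination attacks the only benzylic C–H bonds, since the acyl chloride and the acetate deactivate the ring toward nuclear bromination and the acetyl C–H bonds are polarity-mismatched for the bromine atom.

Step 5
Reactants: 3 (E)-octadec-2-enal; 7 2-acetoxy-6-(bromomethyl)benzoyl chloride
Product: 9 (1E,3Z)-octadeca-1,3-dien-1-yl 2-acetoxy-6-(bromomethyl)benzoate, via potassium dienolate 8 (not isolated)
Conditions: KOtBu (1.0 equiv), THF, −78 °C, slow addition of 3; then transfer into 7 (1.05 equiv), THF, −78 to −40 °C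
Reagents that add atoms: none
Why: Kinetic γ-deprotonation of the s-trans enal should give the (1E)-dienolate (3Z expected from the syn effect, and of no consequence later), and O-acylation of a potassium dienolate by the hard acyl chloride should outrun attack at the benzylic bromide or the aryl acetate at low temperature.

Step 6
Reactants: 9 (1E,3Z)-octadeca-1,3-dien-1-yl 2-acetoxy-6-(bromomethyl)benzoate
Product: 11 (R)-8-acetoxy-3-[(1E,3E)-heptadeca-1,3-dien-1-yl]isochroman-1-one, via allylpalladium bromide 10 (not isolated)
Conditions: Pd2(dba)3 (2.5 mol %), BINOL-derived phosphoramidite with a bis(1-phenylethyl)amino group (10 mol %, enantiomer as in the assumption), Li2CO3 (2 equiv), 1,4-dioxane (0.01 M), 50 °C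
Reagents that add atoms: none
Why: Proposed new method: zerovalent palladium inserts into the benzylic C4–Br bond of 9, the benzylpalladium bromide adds across the enol-ester alkene C3=C1' in a 6-exo-trig migratory insertion that forms C4–C3 and closes the lactone ring, the metal settles as the η3-allyl complex 10 over C1'–C3', and β-hydride elimination of a C4' hydrogen releases the (1'E,3'E)-diene while Li2CO3 takes up HBr. The closest known reaction types are the Mizoroki-Heck cyclisation of benzylic halides, the enantioselective intermolecular Mizoroki-Heck benzylation of cyclic enol ethers at their oxygen-bearing carbon with phosphoramidite ligands, asymmetric Heck insertion into 1,3-dienes to give allylpalladium species, and the palladium-catalysed elimination of allylpalladium species to 1,3-dienes, and what is new is their union on an acyclic dienol ester. The only new stereocentre, C3, is fixed in the insertion, where the chiral ligand on palladium selects one face of the geometrically defined (1E)-alkene, whereas later η3-η1-η3 shifts touch only C1'–C3' and so erase the 3Z geometry of 9 without reaching C3. Regioselectivity is secured by the substrate in three ways: the ester tether gives a six-membered ring only at C3 (seven to nine ring atoms at C1'–C3'), attack at the diene terminus is the only mode that yields a stabilised allyl complex, and enol esters prefer to take up carbon at the oxygen-bearing carbon. The elimination must take C4'–H and not C3–H, which is plausible because C3–H is tertiary, ring-bound and made less hydridic by the acyloxy group while C4' offers two unhindered hydrogens, and the syn,syn form of the allyl complex leads to E geometry at both alkenes. Chemoselectivity for 9 over the dienylic ester 11 rests on the much faster oxidative addition of a benzylic bromide than of a hindered allylic benzoate, so the reaction is stopped at full conversion.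

Step 7
Reactants: 11 (R)-8-acetoxy-3-[(1E,3E)-heptadeca-1,3-dien-1-yl]isochroman-1-one
Product: 12 (R)-3-[(1E,3E)-heptadeca-1,3-dien-1-yl]-8-hydroxyisochroman-1-one (target)
Conditions: K2CO3 (0.2 equiv), MeOH, 0 °C; then aq. NH4Cl
Reagents that add atoms: none
Why: Base-catalysed transesterification cleaves the unhindered aryl acetate much faster than the di-ortho-substituted lactone carbonyl, and C3 carries no acidic hydrogen, so its configuration should hold.

Compound list
1 | heptadec-1-ene | C=CCCCCCCCCCCCCCCC | starting material
2 | (E)-but-2-enal | C/C=C/C=O | starting material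
3 | (E)-octadec-2-enal | CCCCCCCCCCCCCCC/C=C/C=O | intermediate
4 | 2-hydroxy-6-methylbenzoic acid | Cc1cccc(O)c1C(=O)O | starting material
5 | 2-acetoxy-6-methylbenzoic acid | Cc1cccc(OC(C)=O)c1C(=O)O | intermediate
6 | 2-acetoxy-6-methylbenzoyl chloride | Cc1cccc(OC(C)=O)c1C(=O)Cl | intermediate
7 | 2-acetoxy-6-(bromomethyl)benzoyl chloride | BrCc1cccc(OC(C)=O)c1C(=O)Cl | intermediate
8 | potassium (1E,3Z)-octadeca-1,3-dien-1-olate | CCCCCCCCCCCCCC/C=C\C=C\[O-].[K+] | intermediate
9 | (1E,3Z)-octadeca-1,3-dien-1-yl 2-acetoxy-6-(bromomethyl)benzoate | CCCCCCCCCCCCCC/C=C\C=C\OC(=O)c1c(CBr)cccc1OC(C)=O | intermediate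
10 | allylpalladium bromide of the cyclised lactone (η3 over C1'–C3', drawn in its η1 form at C3', phosphoramidite omitted) | CCCCCCCCCCCCCCC([Pd]Br)/C=C/[C@H]1Cc2cccc(OC(C)=O)c2C(=O)O1 | intermediate
11 | (R)-8-acetoxy-3-[(1E,3E)-heptadeca-1,3-dien-1-yl]isochroman-1-one | CCCCCCCCCCCCC/C=C/C=C/[C@H]1Cc2cccc(OC(C)=O)c2C(=O)O1 | intermediate
12 | (R)-3-[(1E,3E)-heptadeca-1,3-dien-1-yl]-8-hydroxyisochroman-1-one | CCCCCCCCCCCCC/C=C/C=C/[C@H]1Cc2cccc(O)c2C(=O)O1 | target

Total step count: 7
Longest linear sequence: 6 steps (4 → 5 → 6 → 7 → 9 → 11 → 12)

Steps most likely to fail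

1. Step 6 (the labelled step).
- β-Hydride elimination may turn toward C3–H, with drift to the aromatic isocoumarin.
- The carboxylate may leave from the allylpalladium stage, or zerovalent palladium may re-ionise the dienylic ester.
- Insertion may be slow because the ester must leave its preferred conformation.
- Facial selectivity in the insertion may be poor.

The fallback uses known chemistry only, sets out from 4 and returns at 12.
- Acid 4 is condensed with acetone (trifluoroacetic anhydride, trifluoroacetic acid, 0 °C to rt) to 2,2,5-trimethyl-4H-1,3-benzodioxin-4-one F1.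
- Tetradecanal is extended in a vinylogous Horner-Wadsworth-Emmons reaction with diethyl (E)-4-[methoxy(methyl)amino]-4-oxobut-2-enylphosphonate (LiN(SiMe3)2, THF, −78 °C to rt) to (2E,4E)-N-methoxy-N-methyloctadeca-2,4-dienamide F2.
- Lateral deprotonation of F1 (LiN(iPr)2, 2 equiv, THF, −78 °C) and acylation with F2 gives 2,2-dimethyl-5-[(3E,5E)-2-oxononadeca-3,5-dien-1-yl]-4H-1,3-benzodioxin-4-one F3.
- Corey-Bakshi-Shibata reduction with the (S)-2-methyl-oxazaborolidine and catecholborane (toluene, −78 °C) treats the dienyl group as the large substituent. It should give 5-[(2R,3E,5E)-2-hydroxynonadeca-3,5-dien-1-yl]-2,2-dimethyl-4H-1,3-benzodioxin-4-one F4.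
- NaH in THF at 0 °C lets the alkoxide attack the dioxinone carbonyl, which closes the lactone, frees O8 and gives 12.

2. Step 5.
- The dienolate may be alkylated by the benzylic bromide or may attack the aryl acetate, because the di-ortho-substituted acyl chloride reacts slowly.
- The enal may condense with itself under base.
- The geometry at C3=C1' may be mixed.

The fallback sets out from 3 and 7 and returns at 9. It avoids a stoichiometric enolate.
- Enal 3 is silylated (TMSOTf, Et3N, Et2O, 0 °C) to (1E,3Z)-1-(trimethylsilyloxy)octadeca-1,3-diene F5, which can be purified.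
- Chloride 7 is converted with KHF2 (CH2Cl2/H2O, rt) into 2-acetoxy-6-(bromomethyl)benzoyl fluoride F6.
- The two are joined by fluoride-catalysed O-acylation of the silyl dienol ether (tetrabutylammonium difluorotriphenylsilicate, 5 mol %, THF, −20 °C) to give 9.

3. Step 4.
- Over-bromination may give the dibromide.
- Some nuclear bromination may occur.
- The acyl chloride and benzyl bromide pair may collapse to the phthalide on contact with moisture.

The fallback sets out from 5 and returns at 7. It uses the phthalide on purpose.
- Acid 5 is lactonised at its methyl group by carboxylate-directed benzylic C–H acyloxylation (Pd(OAc)2, N-acetyl-L-leucine, Ag2CO3, K2HPO4, chlorobenzene, 140 °C) to 7-acetoxyphthalide F7.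
- HBr in acetic acid at rt opens it to 2-acetoxy-6-(bromomethyl)benzoic acid F8.
- Oxalyl chloride with catalytic DMF in CH2Cl2 at 0 °C gives 7.

Further compounds
F1 | step 6 | 2,2,5-trimethyl-4H-1,3-benzodioxin-4-one | Cc1cccc2OC(C)(C)OC(=O)c12
F2 | step 6 | (2E,4E)-N-methoxy-N-methyloctadeca-2,4-dienamide | CCCCCCCCCCCCC/C=C/C=C/C(=O)N(C)OC
F3 | step 6 | 2,2-dimethyl-5-[(3E,5E)-2-oxononadeca-3,5-dien-1-yl]-4H-1,3-benzodioxin-4-one | CCCCCCCCCCCCC/C=C/C=C/C(=O)Cc1cccc2OC(C)(C)OC(=O)c12
F4 | step 6 | 5-[(2R,3E,5E)-2-hydroxynonadeca-3,5-dien-1-yl]-2,2-dimethyl-4H-1,3-benzodioxin-4-one | CCCCCCCCCCCCC/C=C/C=C/[C@H](O)Cc1cccc2OC(C)(C)OC(=O)c12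
F5 | step 5 | (1E,3Z)-1-(trimethylsilyloxy)octadeca-1,3-diene | CCCCCCCCCCCCCC/C=C\C=C\O[Si](C)(C)C
F6 | step 5 | 2-acetoxy-6-(bromomethyl)benzoyl fluoride | BrCc1cccc(OC(C)=O)c1C(F)=O
F7 | step 4 | 7-acetoxyphthalide | CC(=O)Oc1cccc2COC(=O)c12
F8 | step 4 | 2-acetoxy-6-(bromomethyl)benzoic acid | BrCc1cccc(OC(C)=O)c1C(=O)O
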